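**Retrosynthetic overview**
1. Target 27 ⇐ desilylation of 26 ⇐ Heck coupling of the C4-vinyl group of 19 with bromodienamide 25 (the cyclopentenone ring is bought).
2. Enamide C2–N ⇐ copper-catalysed amidation of α-iodo epoxy-enone 14 with (2E,4R)-4-methyloct-2-enamide 18 (from a Roche-type bromo alcohol).
3. Epoxide ⇐ substrate-controlled nucleophilic epoxidation of enone 11, anti to the C4 silyloxy group.
4. Carbocycle and C4 ⇐ Diels–Alder reaction of Rawal's diene with the (S)-lactic-acid-derived methylene dioxolanone 5, which adds anti to its tert-butyl group.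
5. Ring order: dioxolanone (temporary) → cyclohexene (Diels–Alder) → oxirane.

Assumption: (S)-3-bromo-2-methylpropan-1-ol, Rawal's diene, glutaconaldehyde potassium salt and 2-amino-3-hydroxycyclopent-2-en-1-one hydrochloride are taken as catalogue chemicals.

The target has the C4 hydroxyl anti to the epoxide oxygen (4R,5R,6S in cyclohexenone numbering; 1S,5R,6R in the bicyclic names below).

**Step 1**
Reactants: 1 (S)-lactic acid; 2 pivalaldehyde
Product: 3 (2S,5S)-2-tert-butyl-5-methyl-1,3-dioxolan-4-one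
Conditions: TsOH·H2O (cat.), H2SO4 (cat.), pentane, reflux, Dean–Stark; recrystallise Et2O/pentane, −78 °C
Reagents that add atoms: none
Why: Acid-catalysed acetalisation (Seebach dioxolanone); the lactic acid stereocentre sets the acetal carbon cis, and crystallisation removes the trans isomer.

**Step 2**
Reactants: 3 (2S,5S)-2-tert-butyl-5-methyl-1,3-dioxolan-4-one
Product: 5 (2S)-2-tert-butyl-5-methylidene-1,3-dioxolan-4-one, via bromo dioxolanone 4 (not isolated)
Conditions: NBS, AIBN (cat.), PhCF3, 85 °C; then Et3N, 0 °C → rt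
Reagents that add atoms: none
Why: Wohl–Ziegler radical bromination at C5 then E2 dehydrobromination; the lactate carbon becomes sp2 while the acetal carbon (2S) retains the stereochemical information.

**Step 3**
Reactants: 5 (2S)-2-tert-butyl-5-methylidene-1,3-dioxolan-4-one; 6 Rawal's diene, (E)-3-[(tert-butyldimethylsilyl)oxy]-N,N-dimethylbuta-1,3-dien-1-amine
Product: 7 (2S,5R)-2-tert-butyl-8-[(tert-butyldimethylsilyl)oxy]-6-(dimethylamino)-1,3-dioxaspiro[4.5]dec-7-en-4-one (epimers at C6, inconsequential)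
Conditions: toluene, 40 °C, 24 h; concentrate
Reagents that add atoms: none
Why: Normal-demand Diels–Alder reaction forms the carbocycle; the amino terminus bonds to the acyloxy-bearing carbon, and the diene adds to the face anti to the tert-butyl group, setting the spiro carbon (future C4).

**Step 4**
Reactants: 7 (2S,5R)-2-tert-butyl-8-[(tert-butyldimethylsilyl)oxy]-6-(dimethylamino)-1,3-dioxaspiro[4.5]dec-7-en-4-one
Product: 10 (S)-4-ethenyl-4-hydroxycyclohex-2-en-1-one, via lactol 8 (not isolated), via vinyl carbinol 9 (not isolated)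
Conditions: iBu2AlH (1.1 equiv), toluene, −78 °C; then Ph3P=CH2 (from Ph3PCH3Br, KN(SiMe3)2; 4 equiv), THF, −78 °C → rt; then 1 M HCl, 0 °C → rt
Reagents that add atoms: methyltriphenylphosphonium bromide (used as its ylide), C[P+](c1ccccc1)(c1ccccc1)c1ccccc1.[Br-]
Why: Partial DIBAL reduction gives the lactol, which opens (losing pivalaldehyde) to the aldehyde for Wittig methylenation; acid then hydrolyses the silyl enol ether and eliminates Me2NH (E1cB) to the enone, leaving the quaternary carbinol untouched.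

**Step 5**
Reactants: 10 (S)-4-ethenyl-4-hydroxycyclohex-2-en-1-one
Product: 11 (S)-4-ethenyl-4-[(triethylsilyl)oxy]cyclohex-2-en-1-one
Conditions: Et3SiOTf, 2,6-lutidine, CH2Cl2, −78 °C
Reagents that add atoms: triethylsilyl triflate, CC[Si](CC)(CC)OS(=O)(=O)C(F)(F)F
Why: Silylation of the tertiary alcohol removes its syn-directing hydrogen bond and makes the oxygen face the hindered one.

**Step 6**
Reactants: 11 (S)-4-ethenyl-4-[(triethylsilyl)oxy]cyclohex-2-en-1-one
Product: 12 (1S,5S,6R)-5-ethenyl-5-[(triethylsilyl)oxy]-7-oxabicyclo[4.1.0]heptan-2-one (epoxide anti to OSiEt3)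
Conditions: tBuOOH (decane), DBU, CH2Cl2, 0 °C → rt
Reagents that add atoms: tert-butyl hydroperoxide, CC(C)(C)OO
Why: Weitz–Scheffer nucleophilic epoxidation; the peroxide adds to the β-carbon anti to the pseudo-axial silyloxy group (steric and σ*C–O control), so the oxirane is trans to oxygen and cis to the vinyl group.

**Step 7**
Reactants: 12 (1S,5S,6R)-5-ethenyl-5-[(triethylsilyl)oxy]-7-oxabicyclo[4.1.0]heptan-2-one
Product: 13 (1S,5R,6R)-5-ethenyl-5-[(triethylsilyl)oxy]-7-oxabicyclo[4.1.0]hept-3-en-2-one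
Conditions: LiN(iPr)2, THF, −78 °C; then PhS(Cl)=NtBu, −78 °C
Reagents that add atoms: none
Why: Mukaiyama dehydrogenation; the only enolisable CH2 gives the lithium enolate, which is sulfenylated at carbon and undergoes syn-elimination to the enone without touching the stereocentres.

**Step 8**
Reactants: 13 (1S,5R,6R)-5-ethenyl-5-[(triethylsilyl)oxy]-7-oxabicyclo[4.1.0]hept-3-en-2-one
Product: 14 (1S,5R,6R)-5-ethenyl-3-iodo-5-[(triethylsilyl)oxy]-7-oxabicyclo[4.1.0]hept-3-en-2-one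
Conditions: I2, pyridine, CH2Cl2, 0 °C → rt, dark
Reagents that add atoms: iodine, II
Why: Johnson α-iodination of an enone (Baylis–Hillman-type addition of pyridine, iodination of the enolate, elimination).

**Step 9**
Reactants: 15 (S)-3-bromo-2-methylpropan-1-ol
Product: 16 (R)-2-methylhexan-1-ol
Conditions: nPrMgBr (3 equiv), Li2CuCl4 (3 mol %), THF, −78 °C → rt
Reagents that add atoms: n-propylmagnesium bromide, CCC[Mg]Br
Why: Kochi-type copper-catalysed sp3–sp3 coupling at the primary bromide; the stereocentre is not involved (the descriptor changes only through priorities).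

**Step 10**
Reactants: 16 (R)-2-methylhexan-1-ol
Product: 18 (2E,4R)-4-methyloct-2-enamide, via aldehyde 17 (not isolated)
Conditions: PhI(OAc)2, TEMPO (10 mol %), CH2Cl2, rt; then Ph3P=CHCONH2, rt → 40 °C
Reagents that add atoms: (carbamoylmethylene)triphenylphosphorane, NC(=O)C=P(c1ccccc1)(c1ccccc1)c1ccccc1
Why: TEMPO/PhI(OAc)2 oxidation and in situ Wittig reaction with a stabilised ylide gives the E-enamide under non-basic conditions that do not epimerise the α-stereocentre.

**Step 11**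
Reactants: 14 (1S,5R,6R)-5-ethenyl-3-iodo-5-[(triethylsilyl)oxy]-7-oxabicyclo[4.1.0]hept-3-en-2-one; 18 (2E,4R)-4-methyloct-2-enamide
Product: 19 (2E,4R)-N-[(1S,5R,6R)-5-ethenyl-2-oxo-5-[(triethylsilyl)oxy]-7-oxabicyclo[4.1.0]hept-3-en-3-yl]-4-methyloct-2-enamide
Conditions: CuI (10 mol %), MeNHCH2CH2NHMe (20 mol %), Cs2CO3, toluene, 60 °C
Reagents that add atoms: none
Why: Goldberg–Buchwald copper-catalysed amidation of the alkenyl iodide with retention of the alkene position; any core material from minor-face Diels–Alder addition is now a diastereomer and is removed by chromatography.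

**Step 12**
Reactants: 20 glutaconaldehyde potassium salt, potassium (1E,3E)-5-oxopenta-1,3-dien-1-olate
Product: 21 (2E,4E)-5-bromopenta-2,4-dienal
Conditions: Ph3PBr2, CH2Cl2, 0 °C → rt
Reagents that add atoms: triphenylphosphine dibromide, BrP(Br)(c1ccccc1)(c1ccccc1)c1ccccc1
Why: Deoxybromination of the vinylogous carboxylate by the bromophosphonium reagent (addition–elimination) gives the thermodynamic E,E-bromodienal.

**Step 13**
Reactants: 21 (2E,4E)-5-bromopenta-2,4-dienal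
Product: 22 (2E,4E)-5-bromopenta-2,4-dienoic acid
Conditions: NaClO2, NaH2PO4, 2-methylbut-2-ene, tBuOH/H2O, 0 °C → rt
Reagents that add atoms: sodium chlorite, [Na+].[O-]Cl=O
Why: Pinnick oxidation converts the enal to the acid without touching the bromodiene.

**Step 14**
Reactants: 22 (2E,4E)-5-bromopenta-2,4-dienoic acid; 23 2-amino-3-hydroxycyclopent-2-en-1-one hydrochloride
Product: 25 (2E,4E)-5-bromo-N-(2-hydroxy-5-oxocyclopent-1-en-1-yl)penta-2,4-dienamide, via acid chloride 24 (not isolated)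
Conditions: (COCl)2, DMF (cat.), CH2Cl2, 0 °C → rt; then 23, Et3N, CH2Cl2/DMF, 0 °C
Reagents that add atoms: none
Why: Acid chloride formation and N-acylation of the vinylogous amine (any O-acyl product transfers to nitrogen) gives the known type of bromodienamide.

**Step 15**
Reactants: 19 (2E,4R)-N-[(1S,5R,6R)-5-ethenyl-2-oxo-5-[(triethylsilyl)oxy]-7-oxabicyclo[4.1.0]hept-3-en-3-yl]-4-methyloct-2-enamide; 25 (2E,4E)-5-bromo-N-(2-hydroxy-5-oxocyclopent-1-en-1-yl)penta-2,4-dienamide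
Product: 26 (2E,4R)-N-[(1S,5R,6R)-5-[(1E,3E,5E)-7-[(2-hydroxy-5-oxocyclopent-1-en-1-yl)amino]-7-oxohepta-1,3,5-trien-1-yl]-2-oxo-5-[(triethylsilyl)oxy]-7-oxabicyclo[4.1.0]hept-3-en-3-yl]-4-methyloct-2-enamide
Conditions: Pd(OAc)2 (10 mol %), Bu4NCl, NaHCO3, DMF, 50 °C
Reagents that add atoms: none
Why: Mizoroki–Heck reaction under Jeffery conditions; zerovalent palladium inserts into the C–Br bond, the dienyl group adds to the terminal vinyl carbon, and β-hydride elimination is possible only on the new side (C4 is quaternary), giving the E,E,E-triene.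

**Step 16**
Reactants: 26 (the triethylsilyl ether of the target)
Product: 27 (2E,4R)-N-[(1S,5R,6R)-5-hydroxy-5-[(1E,3E,5E)-7-[(2-hydroxy-5-oxocyclopent-1-en-1-yl)amino]-7-oxohepta-1,3,5-trien-1-yl]-2-oxo-7-oxabicyclo[4.1.0]hept-3-en-3-yl]-4-methyloct-2-enamide (target)
Conditions: HF·pyridine, pyridine, THF, 0 °C
Reagents that add atoms: none
Why: Buffered fluoride desilylation frees the tertiary alcohol under non-basic conditions, avoiding Payne migration of the anti-hydroxy epoxide.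

**Compound list**
1 | (S)-lactic acid | C[C@H](O)C(=O)O | starting material
2 | pivalaldehyde | CC(C)(C)C=O | starting material
3 | (2S,5S)-2-tert-butyl-5-methyl-1,3-dioxolan-4-one | CC(C)(C)[C@H]1O[C@@H](C)C(=O)O1 | intermediate
4 | (2R,5R)-5-bromo-2-tert-butyl-5-methyl-1,3-dioxolan-4-one | CC(C)(C)[C@H]1O[C@](C)(Br)C(=O)O1 | intermediate
5 | (2S)-2-tert-butyl-5-methylidene-1,3-dioxolan-4-one | CC(C)(C)[C@H]1OC(=C)C(=O)O1 | intermediate
6 | Rawal's diene, (E)-3-[(tert-butyldimethylsilyl)oxy]-N,N-dimethylbuta-1,3-dien-1-amine | CN(C)/C=C/C(=C)O[Si](C)(C)C(C)(C)C | starting material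
7 | (2S,5R)-2-tert-butyl-8-[(tert-butyldimethylsilyl)oxy]-6-(dimethylamino)-1,3-dioxaspiro[4.5]dec-7-en-4-one (C6 epimers) | CC(C)(C)[C@H]1O[C@@]2(CCC(O[Si](C)(C)C(C)(C)C)=CC2N(C)C)C(=O)O1 | intermediate
8 | (2S,5R)-2-tert-butyl-8-[(tert-butyldimethylsilyl)oxy]-6-(dimethylamino)-1,3-dioxaspiro[4.5]dec-7-en-4-ol (lactol, formed as its aluminate) | CC(C)(C)[C@H]1O[C@@]2(CCC(O[Si](C)(C)C(C)(C)C)=CC2N(C)C)C(O)O1 | intermediate
9 | (1S)-4-[(tert-butyldimethylsilyl)oxy]-2-(dimethylamino)-1-ethenylcyclohex-3-en-1-ol | C1C[C@](O)(C=C)C(N(C)C)C=C1O[Si](C)(C)C(C)(C)C | intermediate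
10 | (S)-4-ethenyl-4-hydroxycyclohex-2-en-1-one | O=C1CC[C@](O)(C=C)C=C1 | intermediate
11 | (S)-4-ethenyl-4-[(triethylsilyl)oxy]cyclohex-2-en-1-one | O=C1CC[C@](O[Si](CC)(CC)CC)(C=C)C=C1 | intermediate
12 | (1S,5S,6R)-5-ethenyl-5-[(triethylsilyl)oxy]-7-oxabicyclo[4.1.0]heptan-2-one | C1C[C@](O[Si](CC)(CC)CC)(C=C)[C@@H]2O[C@@H]2C1=O | intermediate
13 | (1S,5R,6R)-5-ethenyl-5-[(triethylsilyl)oxy]-7-oxabicyclo[4.1.0]hept-3-en-2-one | C1=C[C@](O[Si](CC)(CC)CC)(C=C)[C@@H]2O[C@@H]2C1=O | intermediate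
14 | (1S,5R,6R)-5-ethenyl-3-iodo-5-[(triethylsilyl)oxy]-7-oxabicyclo[4.1.0]hept-3-en-2-one | IC1=C[C@](O[Si](CC)(CC)CC)(C=C)[C@@H]2O[C@@H]2C1=O | intermediate
15 | (S)-3-bromo-2-methylpropan-1-ol | OC[C@H](C)CBr | starting material
16 | (R)-2-methylhexan-1-ol | OC[C@H](C)CCCC | intermediate
17 | (R)-2-methylhexanal | O=C[C@H](C)CCCC | intermediate
18 | (2E,4R)-4-methyloct-2-enamide | CCCC[C@@H](C)/C=C/C(N)=O | intermediate
19 | (2E,4R)-N-[(1S,5R,6R)-5-ethenyl-2-oxo-5-[(triethylsilyl)oxy]-7-oxabicyclo[4.1.0]hept-3-en-3-yl]-4-methyloct-2-enamide | CCCC[C@@H](C)/C=C/C(=O)NC1=C[C@](O[Si](CC)(CC)CC)(C=C)[C@@H]2O[C@@H]2C1=O | intermediate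
20 | glutaconaldehyde potassium salt | [K+].[O-]/C=C/C=C/C=O | starting material
21 | (2E,4E)-5-bromopenta-2,4-dienal | Br/C=C/C=C/C=O | intermediate
22 | (2E,4E)-5-bromopenta-2,4-dienoic acid | Br/C=C/C=C/C(=O)O | intermediate
23 | 2-amino-3-hydroxycyclopent-2-en-1-one hydrochloride | NC1=C(O)CCC1=O.Cl | starting material
24 | (2E,4E)-5-bromopenta-2,4-dienoyl chloride | Br/C=C/C=C/C(=O)Cl | intermediate
25 | (2E,4E)-5-bromo-N-(2-hydroxy-5-oxocyclopent-1-en-1-yl)penta-2,4-dienamide | Br/C=C/C=C/C(=O)NC1=C(O)CCC1=O | intermediate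
26 | triethylsilyl ether of the target (name as in step 15) | CCCC[C@@H](C)/C=C/C(=O)NC1=C[C@](O[Si](CC)(CC)CC)(/C=C/C=C/C=C/C(=O)NC2=C(O)CCC2=O)[C@@H]2O[C@@H]2C1=O | intermediate
27 | (2E,4R)-N-[(1S,5R,6R)-5-hydroxy-5-[(1E,3E,5E)-7-[(2-hydroxy-5-oxocyclopent-1-en-1-yl)amino]-7-oxohepta-1,3,5-trien-1-yl]-2-oxo-7-oxabicyclo[4.1.0]hept-3-en-3-yl]-4-methyloct-2-enamide | CCCC[C@@H](C)/C=C/C(=O)NC1=C[C@](O)(/C=C/C=C/C=C/C(=O)NC2=C(O)CCC2=O)[C@@H]2O[C@@H]2C1=O | target

**Step count**
Total: 16 steps. Longest linear sequence: 11 steps (1–8, 11, 15, 16) from (S)-lactic acid.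

**Steps most likely to fail, with fallbacks**

Step 4 (one-pot partial reduction, methylenation and hydrolysis). The lactol aluminate may over-reduce or fail to open for the Wittig reaction. The fallback sets out from 7 and comes back at 9. Reduce 7 fully with LiAlH4 (THF, 0 °C) to the diol (1R)-4-[(tert-butyldimethylsilyl)oxy]-2-(dimethylamino)-1-(hydroxymethyl)cyclohex-3-en-1-ol F1. Oxidise only the primary alcohol with SO3·pyridine/DMSO/iPr2NEt to the hydroxy aldehyde (1R)-4-[(tert-butyldimethylsilyl)oxy]-2-(dimethylamino)-1-hydroxycyclohex-3-ene-1-carbaldehyde F2. Methylenate with Ph3P=CH2 to reach 9, which is hydrolysed to 10 as in step 4.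

Step 11 (copper-catalysed amidation of the α-iodo epoxy-enone). The conjugated primary amide may couple poorly, or the base may degrade 14. The fallback sets out from 12 (using 18) and comes back at 19, bypassing steps 7, 8 and 11.
- Azidate the potassium enolate of 12 (KN(SiMe3)2, THF, −78 °C; 2,4,6-triisopropylbenzenesulfonyl azide; AcOH quench) to the α-azido ketone (1S,5S,6R)-3-azido-5-ethenyl-5-[(triethylsilyl)oxy]-7-oxabicyclo[4.1.0]heptan-2-one F3.
- Treat with Et3N (CH2Cl2, rt); loss of N2 and tautomerisation give the amino enone (1S,5R,6R)-3-amino-5-ethenyl-5-[(triethylsilyl)oxy]-7-oxabicyclo[4.1.0]hept-3-en-2-one F4.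
- Deamidate 18 with tert-butyl nitrite in AcOH to (2E,4R)-4-methyloct-2-enoic acid F5, and convert it with oxalyl chloride into (2E,4R)-4-methyloct-2-enoyl chloride F6.
- Acylate F4 with F6 (pyridine, CH2Cl2) to give 19.

Step 15 (Heck coupling with the bromodienamide). The hindered vinyl group, the free enol of 25 or poor E-selectivity may defeat it. The fallback sets out from 19 and comes back at 26. Cross-metathesis of 19 with vinylboronic acid pinacol ester (second-generation Hoveyda–Grubbs catalyst, CH2Cl2, 40 °C) gives the alkenylboronate (2E,4R)-N-[(1S,5R,6R)-2-oxo-5-[(E)-2-(4,4,5,5-tetramethyl-1,3,2-dioxaborolan-2-yl)ethenyl]-5-[(triethylsilyl)oxy]-7-oxabicyclo[4.1.0]hept-3-en-3-yl]-4-methyloct-2-enamide F7. Suzuki–Miyaura coupling of F7 with 25 (Pd(PPh3)4, aqueous K3PO4, THF, rt) then gives 26.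

**Further compounds**
F1 | step 4 | (1R)-4-[(tert-butyldimethylsilyl)oxy]-2-(dimethylamino)-1-(hydroxymethyl)cyclohex-3-en-1-ol | C1C[C@](O)(CO)C(N(C)C)C=C1O[Si](C)(C)C(C)(C)C
F2 | step 4 | (1R)-4-[(tert-butyldimethylsilyl)oxy]-2-(dimethylamino)-1-hydroxycyclohex-3-ene-1-carbaldehyde | C1C[C@](O)(C=O)C(N(C)C)C=C1O[Si](C)(C)C(C)(C)C
F3 | step 11 | (1S,5S,6R)-3-azido-5-ethenyl-5-[(triethylsilyl)oxy]-7-oxabicyclo[4.1.0]heptan-2-one | [N-]=[N+]=NC1C[C@](O[Si](CC)(CC)CC)(C=C)[C@@H]2O[C@@H]2C1=O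
F4 | step 11 | (1S,5R,6R)-3-amino-5-ethenyl-5-[(triethylsilyl)oxy]-7-oxabicyclo[4.1.0]hept-3-en-2-one | NC1=C[C@](O[Si](CC)(CC)CC)(C=C)[C@@H]2O[C@@H]2C1=O
F5 | step 11 | (2E,4R)-4-methyloct-2-enoic acid | CCCC[C@@H](C)/C=C/C(=O)O
F6 | step 11 | (2E,4R)-4-methyloct-2-enoyl chloride | CCCC[C@@H](C)/C=C/C(=O)Cl
F7 | step 15 | (2E,4R)-N-[(1S,5R,6R)-2-oxo-5-[(E)-2-(4,4,5,5-tetramethyl-1,3,2-dioxaborolan-2-yl)ethenyl]-5-[(triethylsilyl)oxy]-7-oxabicyclo[4.1.0]hept-3-en-3-yl]-4-methyloct-2-enamide | CCCC[C@@H](C)/C=C/C(=O)NC1=C[C@](O[Si](CC)(CC)CC)(/C=C/B2OC(C)(C)C(C)(C)O2)[C@@H]3O[C@@H]3C1=O
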